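**Plan**
- Retrosynthesis: remove the benzyl ethers and cut a temporary C1'=C2' alkene in the side chain by cross-metathesis, giving a 3-vinyl lactone and (S)-10-methoxyundec-1-ene. Then cut the lactone alkyl C–O bond (O2–C3) to a 2-(but-3-ynyl)benzoic acid, and cut its benzylic CH2–CH2 bond to the lateral anion of dibenzyl methyl orsellinate plus a silylated propargylic bromide.
- Enabling feature: C3 of lactone ring B is a carbinol carbon flanked by C4 and side-chain C1'. With C1'=C2' unsaturated, C3 is the substituted end of an allyl unit C3–C1'–C2', and the carboxyl oxygen on C1 (on C8a of ring A) lies 1,6 to it.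
- Forward: ring A is bought. Ring B closes in step 4 by rhodium-catalysed isomerising addition of CO2H to the terminal alkyne (alkyne → allene → π-allyl → O2–C3).
- The chain is then joined at the vinyl group by cross-metathesis, and one hydrogenation removes the helper alkene and the benzyl groups.
- Stereochemistry: C3 comes from the chiral diphosphine on rhodium in step 4; C10' comes from (S)-propylene oxide.

Key step: step 4

Remark (assumption): the sense of induction of the DIOP-type ligand in step 4 is not predicted here. The antipode that gives the 3S vinyl lactone is taken as identified in one pilot run; both antipodes are commercial.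

Step 1
Reactants: 1 methyl 2,4-dihydroxy-6-methylbenzoate (methyl orsellinate)
Product: 2 methyl 2,4-bis(benzyloxy)-6-methylbenzoate
Conditions: BnBr (2.4 equiv), K2CO3 (3 equiv), DMF, 60 °C
Reagents that add atoms: benzyl bromide, BrCc1ccccc1
Why: Williamson etherification of both phenols (the chelated 2-OH needs warm DMF) should give ethers that survive steps 2–7 and leave by hydrogenolysis, which the aliphatic methyl ether of the target tolerates.

Step 2
Reactants: 2 methyl 2,4-bis(benzyloxy)-6-methylbenzoate; 3 3-bromo-1-(trimethylsilyl)prop-1-yne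
Product: 5 methyl 2,4-bis(benzyloxy)-6-[4-(trimethylsilyl)but-3-yn-1-yl]benzoate, via benzylic lithium species 4 (not isolated)
Conditions: LiN(iPr)2 (1.2 equiv), THF, −78 °C; then 3 (1.5 equiv), −78 → −40 °C
Reagents that add atoms: none
Why: Lateral lithiation of the ortho-toluate (the ester acidifies the 6-methyl group) followed by SN2 alkylation should install the four-carbon arm; the silyl cap blocks acetylide proton transfer and SN2' attack, and no stereocenter is formed.

Step 3
Reactants: 5 methyl 2,4-bis(benzyloxy)-6-[4-(trimethylsilyl)but-3-yn-1-yl]benzoate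
Product: 7 2,4-bis(benzyloxy)-6-(but-3-yn-1-yl)benzoic acid, via desilylated methyl ester 6 (not isolated)
Conditions: KOH (8 equiv), EtOH–H2O (4:1), reflux; then aq. HCl, 0 °C
Reagents that add atoms: potassium hydroxide, [K+].[OH-]
Why: Hydroxide should first cleave the C(sp)–Si bond and then saponify the hindered 2,6-disubstituted benzoate under forcing conditions; the isolated terminal alkyne and the benzyl ethers are inert to aqueous alkali at this temperature.

Step 4
Reactants: 7 2,4-bis(benzyloxy)-6-(but-3-yn-1-yl)benzoic acid
Product: 9 (3S)-6,8-bis(benzyloxy)-3-vinylisochroman-1-one, via allenyl acid 8 (not isolated)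
Conditions: [Rh(cod)Cl]2 (2.5 mol %), DIOP (one antipode, see remark; 6 mol %), ClCH2CH2Cl (0.05 M), 70 °C
Reagents that add atoms: none
Why: Mechanism: O–H oxidative addition of the carboxyl group of 7 to monovalent rhodium gives a trivalent rhodium hydride carboxylate, which isomerises the terminal alkyne to the allene 8 by hydrometalation and β-hydride elimination, re-adds to the allene to give a π-allyl over C3–C1'–C2' and closes the O2–C3 bond by reductive elimination at the substituted allyl end, with no by-product. The closest known reaction type is the rhodium/diphosphine-catalysed redox-neutral addition of carboxylic acids to terminal alkynes and allenes to give branched allylic esters, known in enantioselective form and as a lactone- and macrolactone-forming ring closure. Ring B closes in the 6-exo mode, the carboxylate oxygen attacking allyl carbon C3 while C1'=C2' stays outside the ring as a vinyl group. The new stereocenter C3 is controlled by the C2-symmetric chiral diphosphine on rhodium, which differentiates the two faces of the allyl end in the C–O bond-forming step (3S in 9, the spatial arrangement of 3R in the target). The step needs branched rather than linear C–O formation and C–O closure rather than β-hydride loss to an aryl diene; the first is intrinsic to rhodium and reinforced because attack at C2' would demand an eight-membered ring, the second is secured by the carboxylate being held on the metal next to C3.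

Step 5
Reactants: 10 8-bromooct-1-ene; 11 (S)-2-methyloxirane ((S)-propylene oxide)
Product: 13 (2S)-undec-10-en-2-ol, via Grignard reagent 12 (not isolated)
Conditions: Mg, THF, rt → 40 °C; then CuI (10 mol %), 11, −30 → 0 °C; aq. NH4Cl
Reagents that add atoms: none
Why: Copper-catalysed Grignard opening of the epoxide at its unsubstituted carbon (SN2) should give the secondary alcohol; the stereocenter is not touched, so S of the epoxide is carried over as S.

Step 6
Reactants: 13 (2S)-undec-10-en-2-ol
Product: 14 (10S)-10-methoxyundec-1-ene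
Conditions: NaH, THF, 0 °C; MeI, 0 °C → rt
Reagents that add atoms: iodomethane, CI
Why: Williamson methylation of the sodium alkoxide forms only the O–CH3 bond, so the carbinol configuration is retained.

Step 7
Reactants: 9 (3S)-6,8-bis(benzyloxy)-3-vinylisochroman-1-one; 14 (10S)-10-methoxyundec-1-ene
Product: 15 (3S)-6,8-bis(benzyloxy)-3-[(1E,10S)-10-methoxyundec-1-en-1-yl]isochroman-1-one
Conditions: second-generation Grubbs catalyst RuCl2(=CHPh)(PCy3)(H2IMes) (5 mol %), 14 (3 equiv), CH2Cl2, 40 °C
Reagents that add atoms: none
Why: Olefin cross-metathesis between the slowly homodimerising allylic-ester vinyl group of 9 and an excess of the fast-reacting terminal alkene 14 should be driven by loss of ethene; neither stereocenter takes part, and the E isomer drawn and any Z isomer converge in step 8.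

Step 8
Reactants: 15 (3S)-6,8-bis(benzyloxy)-3-[(1E,10S)-10-methoxyundec-1-en-1-yl]isochroman-1-one
Product: 17 (3R)-6,8-dihydroxy-3-[(10S)-10-methoxyundecyl]isochroman-1-one, via saturated dibenzyl lactone 16 (not isolated)
Conditions: H2 (1 atm), 10 % Pd/C, EtOAc–EtOH, rt
Reagents that add atoms: none
Why: Catalytic hydrogenation should first saturate the helper C1'=C2' bond and then hydrogenolyse both benzyl ethers; the lactone, the aliphatic methyl ether and both stereocenters are left alone (the C3 descriptor changes from S to R only through the priority change of the side chain).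

**Compound list**
1 | methyl 2,4-dihydroxy-6-methylbenzoate | COC(=O)c1c(C)cc(O)cc1O | starting material
2 | methyl 2,4-bis(benzyloxy)-6-methylbenzoate | COC(=O)c1c(C)cc(OCc2ccccc2)cc1OCc1ccccc1 | intermediate
3 | 3-bromo-1-(trimethylsilyl)prop-1-yne | C[Si](C)(C)C#CCBr | starting material
4 | methyl 2,4-bis(benzyloxy)-6-(lithiomethyl)benzoate | [Li]Cc1cc(OCc2ccccc2)cc(OCc2ccccc2)c1C(=O)OC | intermediate
5 | methyl 2,4-bis(benzyloxy)-6-[4-(trimethylsilyl)but-3-yn-1-yl]benzoate | COC(=O)c1c(CCC#C[Si](C)(C)C)cc(OCc2ccccc2)cc1OCc1ccccc1 | intermediate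
6 | methyl 2,4-bis(benzyloxy)-6-(but-3-yn-1-yl)benzoate | COC(=O)c1c(CCC#C)cc(OCc2ccccc2)cc1OCc1ccccc1 | intermediate
7 | 2,4-bis(benzyloxy)-6-(but-3-yn-1-yl)benzoic acid | OC(=O)c1c(CCC#C)cc(OCc2ccccc2)cc1OCc1ccccc1 | intermediate
8 | 2,4-bis(benzyloxy)-6-(buta-2,3-dien-1-yl)benzoic acid | OC(=O)c1c(CC=C=C)cc(OCc2ccccc2)cc1OCc1ccccc1 | intermediate
9 | (3S)-6,8-bis(benzyloxy)-3-vinylisochroman-1-one | C=C[C@@H]1Cc2cc(OCc3ccccc3)cc(OCc3ccccc3)c2C(=O)O1 | intermediate
10 | 8-bromooct-1-ene | C=CCCCCCCBr | starting material
11 | (S)-2-methyloxirane | C[C@H]1CO1 | starting material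
12 | oct-7-en-1-ylmagnesium bromide | C=CCCCCCC[Mg]Br | intermediate
13 | (2S)-undec-10-en-2-ol | C[C@H](O)CCCCCCCC=C | intermediate
14 | (10S)-10-methoxyundec-1-ene | CO[C@@H](C)CCCCCCCC=C | intermediate
15 | (3S)-6,8-bis(benzyloxy)-3-[(1E,10S)-10-methoxyundec-1-en-1-yl]isochroman-1-one | CO[C@@H](C)CCCCCCC/C=C/[C@@H]1Cc2cc(OCc3ccccc3)cc(OCc3ccccc3)c2C(=O)O1 | intermediate
16 | (3R)-6,8-bis(benzyloxy)-3-[(10S)-10-methoxyundecyl]isochroman-1-one | CO[C@@H](C)CCCCCCCCC[C@@H]1Cc2cc(OCc3ccccc3)cc(OCc3ccccc3)c2C(=O)O1 | intermediate
17 | (3R)-6,8-dihydroxy-3-[(10S)-10-methoxyundecyl]isochroman-1-one | CO[C@@H](C)CCCCCCCCC[C@@H]1Cc2cc(O)cc(O)c2C(=O)O1 | target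

**Step count**
Total: 8 steps. Longest linear sequence: 6 steps (steps 1, 2, 3, 4, 7, 8); steps 5 and 6 make the side-chain fragment.

**Steps most likely to fail**

Step 4. The enantioselective closure of a small benzo-fused ring is the least precedented part of the route. Face discrimination at the allyl end C3 may be insufficient, or β-hydride loss from the π-allyl to a conjugated aryl diene may outrun C–O reductive elimination. The fallback sets out from 2 and comes back at 9, replacing catalyst control by a chiral-pool aldehyde.
- The lithio species 4 (from 2, LiN(iPr)2, THF, −78 °C) is added to commercial (R)-2,2-dimethyl-1,3-dioxolane-4-carbaldehyde. This gives the alkoxide methyl 2,4-bis(benzyloxy)-6-[(2S)-2-[(4R)-2,2-dimethyl-1,3-dioxolan-4-yl]-2-(lithiooxy)ethyl]benzoate F1.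
- On warming, F1 closes onto the ester to give (3S)-6,8-bis(benzyloxy)-3-[(4R)-2,2-dimethyl-1,3-dioxolan-4-yl]isochroman-1-one F2. This Felkin–Anh anti adduct is expected to predominate with modest facial selectivity and to be separable from its C3 epimer by chromatography.
- Aqueous AcOH at 50 °C should give the diol (3S)-6,8-bis(benzyloxy)-3-[(1R)-1,2-dihydroxyethyl]isochroman-1-one F3.
- 1,1'-Thiocarbonyldiimidazole in THF should give the cyclic thiocarbonate (3S)-6,8-bis(benzyloxy)-3-[(4R)-2-thioxo-1,3-dioxolan-4-yl]isochroman-1-one F4.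
- Corey–Winter olefination of F4 (P(OMe)3, 110 °C) should give 9.

Step 2. Claisen-type self-condensation of the lateral anion with unreacted ester, or proton transfer to the anion, may compete with alkylation. The fallback sets out from 2 and comes back at 7, using a carboxylate dianion that cannot self-condense; it also spares the alkyne the hot alkali of step 3.
- 2 is saponified first (KOH, DMSO–H2O, 100 °C) to 2,4-bis(benzyloxy)-6-methylbenzoic acid F5.
- LiN(iPr)2 (2.2 equiv, THF, −78 → 0 °C) should give the dianion lithium 2,4-bis(benzyloxy)-6-(lithiomethyl)benzoate F6.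
- Alkylation of F6 with 3 should give 2,4-bis(benzyloxy)-6-[4-(trimethylsilyl)but-3-yn-1-yl]benzoic acid F7.
- K2CO3 in MeOH at rt removes the silyl group to give 7.

Step 8. Hydrogenolysis of the allylic C3–O bond on palladium may occur before the alkene is saturated, opening ring B and losing the C3 stereocenter. The fallback sets out from 15 and comes back at 16 and then 17. The two reductions are separated: diimide (from 2-nitrobenzenesulfonohydrazide and Et3N, CH2Cl2, rt) transfers hydrogen to C1'=C2' in a concerted way that cannot ionise the C–O bond, giving isolated 16. Hydrogenolysis of the benzyl ethers of the now non-allylic lactone (H2, Pd/C, EtOAc) then gives 17. No new compound is made.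

**Further compounds**
F1 | step 4 | methyl 2,4-bis(benzyloxy)-6-[(2S)-2-[(4R)-2,2-dimethyl-1,3-dioxolan-4-yl]-2-(lithiooxy)ethyl]benzoate | COC(=O)c1c(C[C@H](O[Li])[C@H]2COC(C)(C)O2)cc(OCc2ccccc2)cc1OCc1ccccc1
F2 | step 4 | (3S)-6,8-bis(benzyloxy)-3-[(4R)-2,2-dimethyl-1,3-dioxolan-4-yl]isochroman-1-one | CC1(C)OC[C@@H](O1)[C@@H]1Cc2cc(OCc3ccccc3)cc(OCc3ccccc3)c2C(=O)O1
F3 | step 4 | (3S)-6,8-bis(benzyloxy)-3-[(1R)-1,2-dihydroxyethyl]isochroman-1-one | OC[C@@H](O)[C@@H]1Cc2cc(OCc3ccccc3)cc(OCc3ccccc3)c2C(=O)O1
F4 | step 4 | (3S)-6,8-bis(benzyloxy)-3-[(4R)-2-thioxo-1,3-dioxolan-4-yl]isochroman-1-one | S=C1OC[C@@H](O1)[C@@H]1Cc2cc(OCc3ccccc3)cc(OCc3ccccc3)c2C(=O)O1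
F5 | step 2 | 2,4-bis(benzyloxy)-6-methylbenzoic acid | Cc1cc(OCc2ccccc2)cc(OCc2ccccc2)c1C(O)=O
F6 | step 2 | lithium 2,4-bis(benzyloxy)-6-(lithiomethyl)benzoate | [Li]Cc1cc(OCc2ccccc2)cc(OCc2ccccc2)c1C(=O)O[Li]
F7 | step 2 | 2,4-bis(benzyloxy)-6-[4-(trimethylsilyl)but-3-yn-1-yl]benzoic acid | C[Si](C)(C)C#CCCc1cc(OCc2ccccc2)cc(OCc2ccccc2)c1C(O)=O
F0 | step 8 | none | none
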